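**Strategy**

The cyclohexane ring is cut at C1–C2 and C3–C4 (C1 carries the propanoic acid chain, C2 is the quaternary carbon, C3 the CHMe carbon, C6 the isopropylidene carbon). The route exploits the contiguous C1–C2–C3 stereotriad: an enantioselective Diels–Alder reaction between an (E)-2-(indol-3-ylmethyl)but-2-enal (its C=C becomes C2–C3) and a 6-vinyloxepinone diene forms both bonds and all three stereocentres at once. The diene is a seven-membered allylic lactone that ties the future carboxyl carbon to the future isopropylidene carbon; the ring fixes the diene geometry and, after reduction of CHO to the C2 methyl, is opened by palladium and tin hydride with allylic transposition, releasing acid and exocyclic alkene together.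

Key step: step 5

Assumption: the facial sense of the (S)-configured oxazaborolidinium catalyst is taken from the formyl C–H···O pre-transition-state model for α-substituted enals; the enantiomeric catalyst is equally available should the sense prove opposite.

**Route**

Step 1
Reactants: 1 (E)-but-2-enal (crotonaldehyde); 2 cyclohexylamine
Product: 3 (1E,2E)-N-cyclohexylbut-2-en-1-imine
Conditions: K2CO3 (anhydrous), Et2O, 0 °C to rt; distil
Reagents that add atoms: none
Why: Imine formation by condensation of the aldehyde with the primary amine under dehydrating conditions should give the conjugated aldimine; no stereocentre is formed.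

Step 2
Reactants: 3 (1E,2E)-N-cyclohexylbut-2-en-1-imine; 4 tert-butyl 3-(bromomethyl)-1H-indole-1-carboxylate
Product: 8 tert-butyl 3-[(2E)-2-formylbut-2-en-1-yl]-1H-indole-1-carboxylate, via lithiated azadiene 5 (not isolated), via alkylated imine 6 (not isolated), via deconjugated aldehyde 7 (not isolated)
Conditions: LDA (LiN(iPr)2), THF, −78 °C; then 4, −78 to −40 °C; aq. oxalic acid, THF, rt; then Et3N (cat.), CH2Cl2, rt
Reagents that add atoms: water, O
Why: Deconjugative α-alkylation of a metalated α,β-unsaturated aldimine (1-azapentadienyl anion) by the reactive indol-3-ylmethyl bromide, followed by imine hydrolysis and base-mediated reconjugation, should give the thermodynamically favoured E enal (CHO trans to the β-methyl, methyl cis to the indolylmethyl group); the stereocentre of 6 and 7 disappears on conjugation.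

Step 3
Reactants: 9 2-methylbut-3-yn-2-ol; 10 pent-4-enoyl chloride
Product: 11 2-methylbut-3-yn-2-yl pent-4-enoate
Conditions: pyridine, DMAP (cat.), CH2Cl2, 0 °C to rt
Reagents that add atoms: none
Why: DMAP-catalysed acylation (esterification) of the tertiary propargylic alcohol by the acid chloride; no stereocentre is formed.

Step 4
Reactants: 11 2-methylbut-3-yn-2-yl pent-4-enoate
Product: 12 6-ethenyl-7,7-dimethyl-4,7-dihydrooxepin-2(3H)-one
Conditions: second-generation Grubbs catalyst RuCl2(=CHPh)(PCy3)(H2IMes) (5 mol%), ethylene (1 atm), CH2Cl2 (5 mM), 40 °C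
Reagents that add atoms: none
Why: Ring-closing enyne metathesis in the exo mode: the ruthenium alkylidene formed at the terminal alkene adds to the alkyne to close the seven-membered ring and the vinylcarbene is turned over by ethylene, with the gem-dimethyl group and dilution favouring cyclisation; no stereocentre is formed and the ring fixes the side-chain CH2 cis to the CMe2–O carbon.

Step 5
Reactants: 8 tert-butyl 3-[(2E)-2-formylbut-2-en-1-yl]-1H-indole-1-carboxylate; 12 6-ethenyl-7,7-dimethyl-4,7-dihydrooxepin-2(3H)-one
Product: 13 tert-butyl 3-{[(5aR,6S,7R)-6-formyl-1,1,7-trimethyl-3-oxo-1,3,4,5,5a,6,7,8-octahydro-2-benzoxepin-6-yl]methyl}-1H-indole-1-carboxylate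
Conditions: (S)-o-tolyl-CBS oxazaborolidine (C24H24BNO, 20 mol%), HN(SO2CF3)2 (18 mol%), 12 (1.5 equiv), CH2Cl2, −78 to −40 °C
Reagents that add atoms: none
Why: The protonated oxazaborolidine binds the formyl oxygen of 8 (formyl C–H···O contact to the ring oxygen, s-trans enal stacked on a phenyl group) and the LUMO-lowered C2=C3 bond of the enal undergoes a concerted, asynchronous [4+2] cycloaddition with the diene of 12. The closest known reaction type is the cationic-oxazaborolidine-catalysed enantioselective Diels–Alder reaction of α-substituted enals with 1-vinylcycloalkenes, which builds formyl-bearing quaternary carbons next to a ring fusion. The cyclohexene ring closes by suprafacial [4+2] cycloaddition, both new σ bonds running from the diene termini to the two enal alkene carbons. The quaternary carbon is set by the catalyst, which should leave open only the enal face from which CHO, C3 and the indolylmethyl group appear clockwise; the CHMe centre follows from the E geometry of 8 (methyl cis to indolylmethyl); the ring-fusion CH follows from the endo position of the boron-bound formyl group, which places the lactone CH2 cis to CHO. The step needs ortho regiochemistry (ring terminus of the diene to the formyl-bearing carbon, vinyl CH2 to the enal β-carbon), secured by the larger HOMO coefficient at the unsubstituted vinyl terminus of the 1-substituted diene and the larger LUMO coefficient at the enal β-carbon, and the lactone ring holds the side-chain CH2 in the outside position of the diene. The N-Boc group keeps the indole from competing as a nucleophile, and a slight excess of oxazaborolidine over the acid avoids free superacid that could ionise the allylic lactone.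

Step 6
Reactants: 13 tert-butyl 3-{[(5aR,6S,7R)-6-formyl-1,1,7-trimethyl-3-oxo-1,3,4,5,5a,6,7,8-octahydro-2-benzoxepin-6-yl]methyl}-1H-indole-1-carboxylate
Product: 15 tert-butyl 3-{[(5aS,6R,7R)-1,1,6,7-tetramethyl-3-oxo-1,3,4,5,5a,6,7,8-octahydro-2-benzoxepin-6-yl]methyl}-1H-indole-1-carboxylate, via tosylhydrazone 14 (not isolated)
Conditions: TsNHNH2, THF, 50 °C; concentrate; catecholborane, CHCl3, 0 °C to rt; then NaOAc·3H2O, 60 °C
Reagents that add atoms: none
Why: Tosylhydrazone formation and Kabalka-type reduction: catecholborane hydroborates the C=N bond, acetate triggers loss of sulfinate and the alkyl diazene collapses with loss of N2 to the methyl group under near-neutral conditions that should leave lactone, carbamate and the trisubstituted alkene untouched; no stereocentre is involved.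

Step 7
Reactants: 15 tert-butyl 3-{[(5aS,6R,7R)-1,1,6,7-tetramethyl-3-oxo-1,3,4,5,5a,6,7,8-octahydro-2-benzoxepin-6-yl]methyl}-1H-indole-1-carboxylate
Product: 17 suaveolindole 3-[(1S,2R,3R)-2-(1H-indol-3-ylmethyl)-2,3-dimethyl-6-(propan-2-ylidene)cyclohexyl]propanoic acid, via N-Boc seco acid 16 (not isolated)
Conditions: Pd(PPh3)4 (5 mol%), Bu3SnH (slow addition), THF, rt; then K2CO3, MeOH, 60 °C; aq. citric acid work-up
Reagents that add atoms: none
Why: Zerovalent palladium should ionise the tertiary allylic lactone to a π-allylpalladium carboxylate (Tsuji–Trost ionisation) and tin hydride should deliver hydride through palladium to the less hindered ring CH terminus (palladium-catalysed allylic hydrogenolysis), releasing the carboxylate and the tetrasubstituted isopropylidene alkene in one event, after which methanolysis of the indole carbamate frees the N–H; the three stereocentres are not involved.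

**Compound list**

1 | (E)-but-2-enal (crotonaldehyde) | C/C=C/C=O | starting material
2 | cyclohexylamine | NC1CCCCC1 | starting material
3 | (1E,2E)-N-cyclohexylbut-2-en-1-imine | C/C=C/C=N/C1CCCCC1 | intermediate
4 | tert-butyl 3-(bromomethyl)-1H-indole-1-carboxylate | CC(C)(C)OC(=O)n1cc(CBr)c2ccccc12 | starting material
5 | lithium (buta-1,3-dien-1-yl)(cyclohexyl)amide, the lithiated 1-azapentadienyl form of 3 | C=C/C=C/N([Li])C1CCCCC1 | intermediate (not isolated)
6 | tert-butyl 3-{2-[(cyclohexylimino)methyl]but-3-en-1-yl}-1H-indole-1-carboxylate (racemic) | C=CC(Cc1cn(C(=O)OC(C)(C)C)c2ccccc12)/C=N/C1CCCCC1 | intermediate (not isolated)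
7 | tert-butyl 3-(2-formylbut-3-en-1-yl)-1H-indole-1-carboxylate (racemic) | C=CC(Cc1cn(C(=O)OC(C)(C)C)c2ccccc12)C=O | intermediate (not isolated)
8 | tert-butyl 3-[(2E)-2-formylbut-2-en-1-yl]-1H-indole-1-carboxylate (β-methyl cis to the indolylmethyl group, trans to CHO) | C/C=C(\Cc1cn(C(=O)OC(C)(C)C)c2ccccc12)C=O | intermediate
9 | 2-methylbut-3-yn-2-ol | CC(C)(O)C#C | starting material
10 | pent-4-enoyl chloride | C=CCCC(=O)Cl | starting material
11 | 2-methylbut-3-yn-2-yl pent-4-enoate | C=CCCC(=O)OC(C)(C)C#C | intermediate
12 | 6-ethenyl-7,7-dimethyl-4,7-dihydrooxepin-2(3H)-one | C=CC1=CCCC(=O)OC1(C)C | intermediate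
13 | tert-butyl 3-{[(5aR,6S,7R)-6-formyl-1,1,7-trimethyl-3-oxo-1,3,4,5,5a,6,7,8-octahydro-2-benzoxepin-6-yl]methyl}-1H-indole-1-carboxylate (CHO cis to the ring-fusion CH2 and trans to the 7-methyl) | O=C1CC[C@@H]2C(=CC[C@@H](C)[C@@]2(C=O)Cc3cn(C(=O)OC(C)(C)C)c4ccccc34)C(C)(C)O1 | intermediate
14 | (E)-N-tosylhydrazone of 13, (5aS,6S,7R) | O=C1CC[C@@H]2C(=CC[C@@H](C)[C@@]2(/C=N/NS(=O)(=O)c3ccc(C)cc3)Cc3cn(C(=O)OC(C)(C)C)c4ccccc34)C(C)(C)O1 | intermediate (not isolated)
15 | tert-butyl 3-{[(5aS,6R,7R)-1,1,6,7-tetramethyl-3-oxo-1,3,4,5,5a,6,7,8-octahydro-2-benzoxepin-6-yl]methyl}-1H-indole-1-carboxylate | O=C1CC[C@@H]2C(=CC[C@@H](C)[C@@]2(C)Cc3cn(C(=O)OC(C)(C)C)c4ccccc34)C(C)(C)O1 | intermediate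
16 | 3-[(1S,2R,3R)-2-{[1-(tert-butoxycarbonyl)-1H-indol-3-yl]methyl}-2,3-dimethyl-6-(propan-2-ylidene)cyclohexyl]propanoic acid | CC(C)=C1CC[C@@H](C)[C@@](C)(Cc2cn(C(=O)OC(C)(C)C)c3ccccc23)[C@@H]1CCC(=O)O | intermediate (not isolated)
17 | suaveolindole, 3-[(1S,2R,3R)-2-(1H-indol-3-ylmethyl)-2,3-dimethyl-6-(propan-2-ylidene)cyclohexyl]propanoic acid | CC(C)=C1CC[C@@H](C)[C@@](C)(Cc2c[nH]c3ccccc23)[C@@H]1CCC(=O)O | target

**Step count**

Total steps: 7. Longest linear sequence: 5 steps (1, 2, 5, 6, 7, or equally 3, 4, 5, 6, 7).

**Steps most likely to fail**

Step 5 (key step). The cationic Lewis acid may ionise the tertiary allylic lactone of the diene or strip the carbamate. Turnover may be slow because the enal is trisubstituted with a bulky α-branch. Facial or endo selectivity may be insufficient. The fallback gives up asymmetric catalysis and acid altogether. It sets out from 8 and 12, which are combined under high pressure (1.3 GPa, CH2Cl2, 40 °C) in a thermal endo-selective Diels–Alder reaction. This should give 13 as a racemate, that is, together with its enantiomer, tert-butyl 3-{[(5aS,6R,7S)-6-formyl-1,1,7-trimethyl-3-oxo-1,3,4,5,5a,6,7,8-octahydro-2-benzoxepin-6-yl]methyl}-1H-indole-1-carboxylate F1. Preparative chromatography on a chiral stationary phase (cellulose tris(3,5-dimethylphenylcarbamate)) then separates the two, and the fallback comes back to the route at 13.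

Step 7. Hydride may be delivered to the tertiary terminus of the π-allyl unit, which would leave an endocyclic alkene and an isopropyl group. β-Hydride elimination to a diene may compete, or ionisation of the hindered allylic ester may be too slow. The fallback replaces the palladium chemistry by ionic hydrogenation. It sets out from 15, which is treated with Et3SiH and BF3·OEt2 in CH2Cl2 at −78 °C. SN1 ionisation of the lactone C–O bond gives the tertiary allyl cation, and the bulky silane should transfer hydride to the less hindered ring terminus. After aqueous work-up this gives 16 directly, where the fallback comes back to the route; the same carbamate methanolysis then leads to 17. No new compound is made.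

Step 4. Ring closure may be outrun by ethylene cross-metathesis of the alkyne or by oligomerisation, because the tertiary ester rarely adopts the cisoid conformer needed for a seven-membered ring. The fallback reaches the lactone by ring expansion instead of ring closure. It does not branch from a numbered intermediate: commercial 2,2-dimethylcyclohexane-1,3-dione F2 takes the place of 9, 10 and 11. Baeyer–Villiger oxidation (mCPBA, NaHCO3, CH2Cl2, migration of the quaternary carbon) should give 7,7-dimethyloxepane-2,6-dione F3. Kinetic enolisation at the only ketone α-CH2 and trapping (KN(SiMe3)2, PhNTf2, THF, −78 °C) gives 7,7-dimethyl-2-oxo-2,3,4,7-tetrahydrooxepin-6-yl trifluoromethanesulfonate F4. Stille coupling with tributyl(vinyl)stannane (Pd(PPh3)4, LiCl, THF, 65 °C) then installs the vinyl group, and the fallback comes back to the route at 12.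

**Further compounds**

F1 | step 5 | tert-butyl 3-{[(5aS,6R,7S)-6-formyl-1,1,7-trimethyl-3-oxo-1,3,4,5,5a,6,7,8-octahydro-2-benzoxepin-6-yl]methyl}-1H-indole-1-carboxylate (enantiomer of 13) | O=C1CC[C@H]2C(=CC[C@H](C)[C@]2(C=O)Cc3cn(C(=O)OC(C)(C)C)c4ccccc34)C(C)(C)O1
F0 | step 7 | none | none
F2 | step 4 | 2,2-dimethylcyclohexane-1,3-dione | CC1(C)C(=O)CCCC1=O
F3 | step 4 | 7,7-dimethyloxepane-2,6-dione | CC1(C)OC(=O)CCCC1=O
F4 | step 4 | 7,7-dimethyl-2-oxo-2,3,4,7-tetrahydrooxepin-6-yl trifluoromethanesulfonate | CC1(C)OC(=O)CCC=C1OS(=O)(=O)C(F)(F)F
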